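**Retrosynthetic overview**
1. Target acid ⇒ methyl ester. The 1,2-dioxane (second ring, formed last) is cut at both C–O bonds (C6–O and C3–O), giving a threo C6 alcohol that carries an (E)-enoate, plus H2O2; they are joined by a one-pot triflate SN2 / 6-exo oxa-Michael annulation (C6 inverted, C3 set trans).
2. Hydroxy-enoate ⇒ lactol + Ph3P=CHCO2Me; lactol ⇒ trans-oxolane-2-carbaldehyde + a three-carbon acetal Grignard reagent (chelation control sets C6).
3. (7Z,9E)-Diene side chain ⇒ Wittig reaction of a C17 phosphonium ylide (from a chloride handle) with (2E)-hepta-2,6-dienal (from pent-4-enal).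
4. trans-2,5-Oxolane (first ring) ⇒ C7–O bond by cobalt-catalysed aerobic oxidative cyclisation of (5R)-12-chlorododec-1-en-5-ol, made from (S)-1,2-epoxy-5-hexene and 6-chlorohexylmagnesium bromide (C10 from the epoxide).

Assumption: atoms are labelled C1 (CO2H) to C24 along the chain, and (S)-1,2-epoxy-5-hexene is taken as a purchasable single enantiomer (also reachable from (S)-epichlorohydrin and allylmagnesium chloride).

**Route**

Step 1
Reactants: 1 (S)-2-(but-3-en-1-yl)oxirane [(S)-1,2-epoxy-5-hexene]; 2 1-bromo-6-chlorohexane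
Product: 4 (5R)-12-chlorododec-1-en-5-ol, via (6-chlorohexyl)magnesium bromide 3 (not isolated)
Conditions: 2, Mg, THF, 35 °C; then 1, CuI (10 mol %), THF, −40 to 0 °C; H2O
Reagents that add atoms: none
Why: Copper-catalysed SN2 opening of the terminal epoxide at its CH2 carbon by the Grignard reagent (Mg inserts into C–Br only) leaves the C10–O bond untouched, so the epoxide stereocentre is carried over unchanged (S to R only by a priority change).

Step 2
Reactants: 4
Product: 5 [(2S,5R)-5-(7-chloroheptyl)oxolan-2-yl]methanol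
Conditions: Co(modp)2 [bis(1-morpholinocarbamoyl-4,4-dimethylpentane-1,3-dionato)cobalt] (10 mol %), O2 (1 atm), t-BuOOH (10 mol %), i-PrOH, 55 °C
Reagents that add atoms: dioxygen, O=O
Why: Mukaiyama aerobic oxidative cyclisation of a pent-4-en-1-ol under divalent-cobalt catalysis forms the C7–O bond 5-exo through a chair-like transition state with the C10 chain pseudo-equatorial, giving the 2,5-trans ring (new C7 = S, typically ≥95:5), while the exocyclic radical is trapped by O2 and reduced to the primary alcohol by 2-propanol.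

Step 3
Reactants: 5
Product: 7 {7-[(2R,5S)-5-(hydroxymethyl)oxolan-2-yl]heptyl}triphenylphosphonium iodide, via primary iodide 6 (not isolated)
Conditions: NaI (1.5 equiv), PPh3 (1.5 equiv), MeCN, reflux
Reagents that add atoms: sodium iodide, [Na+].[I-]; triphenylphosphine, c1ccc(cc1)P(c1ccccc1)c1ccccc1
Why: Finkelstein exchange of the primary chloride followed by SN2 quaternisation of PPh3 by the primary iodide, with the free alcohol and the ring inert.

Step 4
Reactants: 8 pent-4-enal; 9 (triphenylphosphoranylidene)acetaldehyde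
Product: 10 (2E)-hepta-2,6-dienal
Conditions: toluene, 80 °C
Reagents that add atoms: none
Why: Wittig two-carbon homologation with a stabilised formyl ylide, which gives the (E)-enal.

Step 5
Reactants: 7; 10
Product: 12 [(2S,5R)-5-[(7Z,9E)-tetradeca-7,9,13-trien-1-yl]oxolan-2-yl]methanol, via sodium alkoxide ylide 11 (not isolated)
Conditions: NaN(SiMe3)2 (2.1 equiv), THF, −78 °C; then 10, −78 °C to rt; H2O
Reagents that add atoms: none
Why: Salt-free Wittig olefination of a non-stabilised ylide with an enal adds 1,2 and closes the cis-oxaphosphetane kinetically, giving the (7Z) alkene (about 9:1) while the (9E) alkene of 10 is kept.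

Step 6
Reactants: 12
Product: 13 (2S,5R)-5-[(7Z,9E)-tetradeca-7,9,13-trien-1-yl]oxolane-2-carbaldehyde
Conditions: Dess–Martin periodinane, CH2Cl2, 0 °C to rt; used crude
Reagents that add atoms: none
Why: Dess–Martin oxidation of the primary alcohol is neutral and mild, so the alkenes and the epimerisable C7 centre are not touched.

Step 7
Reactants: 13; 14 2-(2-bromoethyl)-1,3-dioxolane
Product: 17 (5S)-5-[(2S,5R)-5-[(7Z,9E)-tetradeca-7,9,13-trien-1-yl]oxolan-2-yl]oxolan-2-ol (anomer mixture), via dioxolanylethyl Grignard reagent 15 (not isolated), via acetal alcohol 16 (not isolated)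
Conditions: 14, Mg, THF, 25 °C; then 13, MgBr2·OEt2, CH2Cl2, −78 °C; then 1 M HCl, THF, rt
Reagents that add atoms: water, O
Why: Chelation-controlled (Cram-chelate) Grignard addition, in which magnesium bridges the aldehyde and ring oxygens so that the nucleophile enters on the face of the C7 hydrogen and gives the threo (6S) alcohol, followed by acid hydrolysis of the γ-hydroxy acetal to the five-membered lactol.

Step 8
Reactants: 17; 18 methyl (triphenylphosphoranylidene)acetate
Product: 19 methyl (2E,6S)-6-hydroxy-6-[(2S,5R)-5-[(7Z,9E)-tetradeca-7,9,13-trien-1-yl]oxolan-2-yl]hex-2-enoate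
Conditions: PhCO2H (10 mol %), toluene, 50 °C
Reagents that add atoms: none
Why: Wittig olefination of the open hydroxy-aldehyde form of the lactol with a stabilised ylide gives the (E)-enoate under neutral conditions that leave the free C6 alcohol un-cyclised, and the minor erythro epimer from step 7 is removed here by chromatography.

Step 9
Reactants: 19
Product: 22 methyl 2-[(3R,6R)-6-[(2S,5R)-5-[(7Z,9E)-tetradeca-7,9,13-trien-1-yl]oxolan-2-yl]-1,2-dioxan-3-yl]acetate, via C6 triflate 20 (not isolated), via C6 hydroperoxide 21 (not isolated)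
Conditions: Tf2O, 2,6-lutidine, CH2Cl2, −78 °C; then H2O2 (anhydrous, in Et2O, 10 equiv), CsOH·H2O (2.5 equiv), DMF, −40 to 0 °C; then CF3CH2OH, 0 °C to rt
Reagents that add atoms: hydrogen peroxide, OO
Why: Proposed new method: hydrogen peroxide serves as an O–O linchpin in a one-pot stereoinvertive SN2 / oxa-Michael annulation – the hydroperoxide anion (α-effect nucleophile, weakly basic, pKa of H2O2 about 11.6) displaces the cold C6 triflate with inversion (6S alcohol to 6R hydroperoxide 21) before ring-oxygen participation or E2 can compete, the same base deprotonates 21 (pKa about 12.5) and the peroxy anion adds 6-exo-trig to the (E)-enoate through a chair transition state with both ring substituents equatorial, which sets C3 as R (trans-3,6), and the trifluoroethoxide-buffered medium lets any cis isomer equilibrate by retro-Michael/re-addition; the closest known reactions are the perhydrolysis of alkyl sulfonates to hydroperoxides, the double displacement of bis-triflates by stannyl peroxides to cyclic peroxides and the base-mediated oxa-Michael closure of hydroperoxy enoates to 1,2-dioxanes, but their merger with H2O2 itself on an oxolane-flanked secondary triflate that carries the enoate has not been shown.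

Step 10
Reactants: 22
Product: 23 2-[(3R,6R)-6-[(2S,5R)-5-[(7Z,9E)-tetradeca-7,9,13-trien-1-yl]oxolan-2-yl]-1,2-dioxan-3-yl]acetic acid
Conditions: LiOH·H2O, THF/H2O 3:1, 0 °C; then 1 M HCl to pH 4
Reagents that add atoms: lithium hydroxide, [Li+].[OH-]
Why: Cold ester saponification (BAc2) with mild acidification should spare the dialkyl peroxide and leaves C3, C6, C7 and C10 untouched.

**Compound list**
1 | (S)-2-(but-3-en-1-yl)oxirane | C=CCC[C@H]1CO1 | starting material
2 | 1-bromo-6-chlorohexane | ClCCCCCCBr | starting material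
3 | (6-chlorohexyl)magnesium bromide | ClCCCCCC[Mg]Br | intermediate
4 | (5R)-12-chlorododec-1-en-5-ol | ClCCCCCCC[C@@H](O)CCC=C | intermediate
5 | [(2S,5R)-5-(7-chloroheptyl)oxolan-2-yl]methanol | ClCCCCCCC[C@@H]1CC[C@@H](CO)O1 | intermediate
6 | [(2S,5R)-5-(7-iodoheptyl)oxolan-2-yl]methanol | ICCCCCCC[C@@H]1CC[C@@H](CO)O1 | intermediate
7 | {7-[(2R,5S)-5-(hydroxymethyl)oxolan-2-yl]heptyl}triphenylphosphonium iodide | c1ccccc1[P+](c1ccccc1)(c1ccccc1)CCCCCCC[C@@H]1CC[C@@H](CO)O1.[I-] | intermediate
8 | pent-4-enal | C=CCCC=O | starting material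
9 | (triphenylphosphoranylidene)acetaldehyde | O=CC=P(c1ccccc1)(c1ccccc1)c1ccccc1 | starting material
10 | (2E)-hepta-2,6-dienal | C=CCC/C=C/C=O | intermediate
11 | sodium {(2S,5R)-5-[7-(triphenyl-λ5-phosphanylidene)heptyl]oxolan-2-yl}methanolate | c1ccccc1P(c1ccccc1)(c1ccccc1)=CCCCCCC[C@@H]1CC[C@@H](C[O-])O1.[Na+] | intermediate
12 | [(2S,5R)-5-[(7Z,9E)-tetradeca-7,9,13-trien-1-yl]oxolan-2-yl]methanol | C=CCC/C=C/C=C\CCCCCC[C@@H]1CC[C@@H](CO)O1 | intermediate
13 | (2S,5R)-5-[(7Z,9E)-tetradeca-7,9,13-trien-1-yl]oxolane-2-carbaldehyde | C=CCC/C=C/C=C\CCCCCC[C@@H]1CC[C@@H](C=O)O1 | intermediate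
14 | 2-(2-bromoethyl)-1,3-dioxolane | BrCCC1OCCO1 | starting material
15 | [2-(1,3-dioxolan-2-yl)ethyl]magnesium bromide | Br[Mg]CCC1OCCO1 | intermediate
16 | (1S)-3-(1,3-dioxolan-2-yl)-1-[(2S,5R)-5-[(7Z,9E)-tetradeca-7,9,13-trien-1-yl]oxolan-2-yl]propan-1-ol | C=CCC/C=C/C=C\CCCCCC[C@@H]1CC[C@@H]([C@@H](O)CCC2OCCO2)O1 | intermediate
17 | (5S)-5-[(2S,5R)-5-[(7Z,9E)-tetradeca-7,9,13-trien-1-yl]oxolan-2-yl]oxolan-2-ol (anomer mixture) | C=CCC/C=C/C=C\CCCCCC[C@@H]1CC[C@@H]([C@@H]2CCC(O)O2)O1 | intermediate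
18 | methyl (triphenylphosphoranylidene)acetate | COC(=O)C=P(c1ccccc1)(c1ccccc1)c1ccccc1 | starting material
19 | methyl (2E,6S)-6-hydroxy-6-[(2S,5R)-5-[(7Z,9E)-tetradeca-7,9,13-trien-1-yl]oxolan-2-yl]hex-2-enoate | C=CCC/C=C/C=C\CCCCCC[C@@H]1CC[C@@H]([C@@H](O)CC/C=C/C(=O)OC)O1 | intermediate
20 | methyl (2E,6S)-6-[(2S,5R)-5-[(7Z,9E)-tetradeca-7,9,13-trien-1-yl]oxolan-2-yl]-6-[(trifluoromethanesulfonyl)oxy]hex-2-enoate | C=CCC/C=C/C=C\CCCCCC[C@@H]1CC[C@@H]([C@@H](OS(=O)(=O)C(F)(F)F)CC/C=C/C(=O)OC)O1 | intermediate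
21 | methyl (2E,6R)-6-hydroperoxy-6-[(2S,5R)-5-[(7Z,9E)-tetradeca-7,9,13-trien-1-yl]oxolan-2-yl]hex-2-enoate | C=CCC/C=C/C=C\CCCCCC[C@@H]1CC[C@@H]([C@H](OO)CC/C=C/C(=O)OC)O1 | intermediate
22 | methyl 2-[(3R,6R)-6-[(2S,5R)-5-[(7Z,9E)-tetradeca-7,9,13-trien-1-yl]oxolan-2-yl]-1,2-dioxan-3-yl]acetate | C=CCC/C=C/C=C\CCCCCC[C@@H]1CC[C@@H]([C@H]2CC[C@H](CC(=O)OC)OO2)O1 | intermediate
23 | 2-[(3R,6R)-6-[(2S,5R)-5-[(7Z,9E)-tetradeca-7,9,13-trien-1-yl]oxolan-2-yl]-1,2-dioxan-3-yl]acetic acid | C=CCC/C=C/C=C\CCCCCC[C@@H]1CC[C@@H]([C@H]2CC[C@H](CC(=O)O)OO2)O1 | target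

**Step count and risks**
Total steps: 10. Longest linear sequence: 9 (steps 1, 2, 3, 5, 6, 7, 8, 9, 10).

Most likely to fail, step 9 (the new annulation). The oxolane oxygen may assist loss of triflate (ring expansion or retention), the hydroperoxide anion may attack sulfur or cause E2, and excess peroxide may perhydrolyse the methyl ester. The fallback uses only known chemistry, sets out from 19 and comes back to the route at 22. Alcohol 19 is triflated as in step 9 and the cold triflate 20 alkylates the cesium salt of 2-methoxypropan-2-yl hydroperoxide (CsOH·H2O, DMF, 0 °C). This mono-protected hydroperoxide can neither bridge two molecules nor close on the enoate, and it gives with inversion the C6 monoperoxyketal F1. Aqueous acetic acid in THF then frees hydroperoxide 21, which is isolated and closed to 22 with Et2NH in CF3CH2OH.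

Second, step 7 (diastereocontrol). The Grignard reagent is delivered in THF, which weakens the magnesium chelate and can erode the threo:erythro ratio. The fallback sets out from 13 and comes back at 16, and sets C6 by hydride delivery instead of carbon addition. The adduct is isolated before hydrolysis as the mixture of 16 and its C6 epimer, the erythro acetal alcohol F2. The mixture is oxidised with Dess–Martin periodinane to the acetal ketone F3, and F3 is reduced with LiBH(s-Bu)3 (THF, −78 °C). Polar Felkin–Anh delivery then gives the threo alcohol 16, which is hydrolysed with 1 M HCl to 17 as before.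

Third, step 10 (hydroxide on a β-peroxy ester). Retro-oxa-Michael ring opening or Kornblum–DeLaMare cleavage of the dioxane can compete with saponification. The fallback sets out from 17 and comes back at 23, carrying an ester that is removed without base. Lactol 17 reacts with tert-butyl (triphenylphosphoranylidene)acetate under the step 8 conditions to give the tert-butyl hydroxy-enoate F4. The step 9 sequence then leads through the tert-butyl triflate F5 and the tert-butyl hydroperoxide F6 to the tert-butyl dioxane ester F7. ZnBr2 in CH2Cl2 at rt cleaves the tert-butyl group to give 23.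

**Further compounds**
F1 | step 9 | methyl (2E,6R)-6-[(2-methoxypropan-2-yl)peroxy]-6-[(2S,5R)-5-[(7Z,9E)-tetradeca-7,9,13-trien-1-yl]oxolan-2-yl]hex-2-enoate | C=CCC/C=C/C=C\CCCCCC[C@@H]1CC[C@@H]([C@H](OOC(C)(C)OC)CC/C=C/C(=O)OC)O1
F2 | step 7 | (1R)-3-(1,3-dioxolan-2-yl)-1-[(2S,5R)-5-[(7Z,9E)-tetradeca-7,9,13-trien-1-yl]oxolan-2-yl]propan-1-ol | C=CCC/C=C/C=C\CCCCCC[C@@H]1CC[C@@H]([C@H](O)CCC2OCCO2)O1
F3 | step 7 | 3-(1,3-dioxolan-2-yl)-1-[(2S,5R)-5-[(7Z,9E)-tetradeca-7,9,13-trien-1-yl]oxolan-2-yl]propan-1-one | C=CCC/C=C/C=C\CCCCCC[C@@H]1CC[C@@H](C(=O)CCC2OCCO2)O1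
F4 | step 10 | tert-butyl (2E,6S)-6-hydroxy-6-[(2S,5R)-5-[(7Z,9E)-tetradeca-7,9,13-trien-1-yl]oxolan-2-yl]hex-2-enoate | C=CCC/C=C/C=C\CCCCCC[C@@H]1CC[C@@H]([C@@H](O)CC/C=C/C(=O)OC(C)(C)C)O1
F5 | step 10 | tert-butyl (2E,6S)-6-[(2S,5R)-5-[(7Z,9E)-tetradeca-7,9,13-trien-1-yl]oxolan-2-yl]-6-[(trifluoromethanesulfonyl)oxy]hex-2-enoate | C=CCC/C=C/C=C\CCCCCC[C@@H]1CC[C@@H]([C@@H](OS(=O)(=O)C(F)(F)F)CC/C=C/C(=O)OC(C)(C)C)O1
F6 | step 10 | tert-butyl (2E,6R)-6-hydroperoxy-6-[(2S,5R)-5-[(7Z,9E)-tetradeca-7,9,13-trien-1-yl]oxolan-2-yl]hex-2-enoate | C=CCC/C=C/C=C\CCCCCC[C@@H]1CC[C@@H]([C@H](OO)CC/C=C/C(=O)OC(C)(C)C)O1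
F7 | step 10 | tert-butyl 2-[(3R,6R)-6-[(2S,5R)-5-[(7Z,9E)-tetradeca-7,9,13-trien-1-yl]oxolan-2-yl]-1,2-dioxan-3-yl]acetate | C=CCC/C=C/C=C\CCCCCC[C@@H]1CC[C@@H]([C@H]2CC[C@H](CC(=O)OC(C)(C)C)OO2)O1
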